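The bromocyclohexanol is cut at the ring bond between the tertiary carbinol carbon C1 (CH3, OH) and the neighbouring ring CH (C2) that carries the two-carbon tether and sits next to the CMe2 carbon C3; read with the tether as a vinyl group, this is a homoallylic tertiary alcohol. A stereoconvergent, ligand-controlled intramolecular Nozaki–Hiyama–Kishi allylation closes the ring: the γ-carbon of an allylchromium adds to a methyl ketone, setting C1 and C2 and leaving the vinyl handle. The precursor is an acyclic bromo keto allylic chloride whose C–Br centre comes from an organocatalytic aldehyde α-bromination. B-alkyl Suzuki union with a geraniol-derived gem-dichloroalkene, methylation and a late bromoetherification finish the target.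

Key step: step 5

Assumption: the antipodes of the amine catalyst (step 2) and of the chromium ligand (step 5) are taken to be those that give the configurations drawn; the E/Z ratio of 8 does not matter.

Step 1
Reactants: 1 methyl 3,3-dimethylpent-4-enoate
Product: 2 3,3-dimethylpent-4-enal
Conditions: DIBAL-H (1.05 equiv), CH2Cl2, −78 °C; Rochelle salt work-up
Reagents that add atoms: none
Why: Partial ester reduction, because at −78 °C the aluminium hemiacetal is stable and gives the aldehyde only on work-up; no stereocentre is involved.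

Step 2
Reactants: 2 3,3-dimethylpent-4-enal
Product: 4 (S)-2-bromo-3,3-dimethylpent-4-en-1-ol, via bromo aldehyde 3 (not isolated)
Conditions: (2R,5R)-2,5-diphenylpyrrolidine (20 mol%), PhCO2H (20 mol%), 4,4-dibromo-2,6-di-tert-butylcyclohexa-2,5-dienone, CH2Cl2/pentane, −24 °C; then NaBH4, MeOH, 0 °C
Reagents that add atoms: 4,4-dibromo-2,6-di-tert-butylcyclohexa-2,5-dien-1-one, CC(C)(C)C1=CC(Br)(Br)C=C(C(C)(C)C)C1=O
Why: Organocatalytic enamine α-bromination of an aldehyde, in which the C2-symmetric amine shields one face of the E-enamine so that Br+ gives the (S)-bromo aldehyde, which is reduced in the same flask before it can racemize.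

Step 3
Reactants: 4 (S)-2-bromo-3,3-dimethylpent-4-en-1-ol
Product: 7 (R)-5-bromo-6,6-dimethyloct-7-en-2-one, via bromo triflate 5 (not isolated), via dimethylhydrazone 6 (not isolated)
Conditions: Tf2O, 2,6-lutidine, CH2Cl2, −78 °C; then lithiated acetone N,N-dimethylhydrazone (from the hydrazone and n-BuLi, 3 equiv), THF, −78 °C; then aq. oxalic acid, Et2O, rt
Reagents that add atoms: acetone N,N-dimethylhydrazone, CC(C)=NN(C)C; water, O
Why: Azaenolate (hydrazone) alkylation by SN2 at the primary triflate of a 2-bromoalkyl triflate, which is displaced far faster than the neopentyl secondary bromide, so the C–Br centre is untouched (the descriptor changes only by priority) and mild acid hydrolysis frees the ketone.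

Step 4
Reactants: 7 (R)-5-bromo-6,6-dimethyloct-7-en-2-one
Product: 8 (R,E)-5-bromo-9-chloro-6,6-dimethylnon-7-en-2-one (E major)
Conditions: (Z)-1,4-dichlorobut-2-ene (3 equiv), second-generation Ru–NHC isopropoxybenzylidene metathesis catalyst (5 mol%), CH2Cl2, 40 °C
Reagents that add atoms: (Z)-1,4-dichlorobut-2-ene, ClC/C=C\CCl
Why: Olefin cross-metathesis of the hindered terminal vinyl group with an excess of a reactive symmetrical partner, the bulk next to the alkene favouring the E product and suppressing homodimerization.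

Step 5
Reactants: 8 (R,E)-5-bromo-9-chloro-6,6-dimethylnon-7-en-2-one
Product: 11 (1R,2R,4R)-4-bromo-2-ethenyl-1,3,3-trimethylcyclohexan-1-ol, via allylchromium(III) species 9 (not isolated), via trimethylsilyl ether 10 (not isolated)
Conditions: CrCl3(thf)3 (10 mol%), chiral tridentate oxazoline–prolinamide ligand (12 mol%), Et3N (20 mol%), Mn powder (3 equiv), TMSCl (2 equiv), THF (0.02 M), rt; then 1 M HCl
Reagents that add atoms: none
Why: Mn(0) recycles Cr(III) to Cr(II), two Cr(II) insert into the allylic C–Cl bond only, and the allylchromium(III) equilibrates by σ–π–σ shifts to the (E)-γ-substituted σ-allyl form whatever the E/Z ratio of 8, so the step is stereoconvergent; its γ-carbon then adds to the methyl ketone and TMSCl frees the alkoxide from chromium. The closest known reaction type is the catalytic Nozaki–Hiyama–Kishi allylation of ketones with chiral oxazoline ligands, used here intramolecularly. The cyclohexane closes in a 6-exo-trig mode with the C=O exocyclic to the forming ring (α-attack would need an eight-membered ring). C1 and C2 are set together by a Zimmerman–Traxler chair fused trans to the forming carbocyclic chair: the E-allyl unit puts the CMe2 carbon equatorial in the metallacycle and hence anti to the carbonyl oxygen, which forces O equatorial and CH3 axial at C1, and the ketone's ring CH2 equatorial in the metallacycle puts the vinyl group equatorial at C2, trans to O. The step needs chemoselectivity for allyl chloride over the neopentyl secondary bromide (secured by the ease of allylic C–Cl insertion), γ-regioselectivity (secured by ring size) and face selectivity relative to C4–Br; the substrate offers only a modest preference for equatorial Br in the same chair, so the absolute sense is imposed by the matched antipode of the ligand on chromium.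

Step 6
Reactants: 11 (1R,2R,4R)-4-bromo-2-ethenyl-1,3,3-trimethylcyclohexan-1-ol
Product: 12 {[(1R,2R,4R)-4-bromo-2-ethenyl-1,3,3-trimethylcyclohexyl]oxy}triethylsilane
Conditions: TESOTf, 2,6-lutidine, CH2Cl2, 0 °C
Reagents that add atoms: triethylsilyl trifluoromethanesulfonate, CC[Si](CC)(CC)OS(=O)(=O)C(F)(F)F
Why: Silylation of a hindered tertiary alcohol with a silyl triflate, needed because the free C1–OH would later attack the bromonium ion in a 6-exo mode.

Step 7
Reactants: 13 geraniol
Product: 14 (2R,3R)-2,3-epoxygeraniol, [(2R,3R)-3-methyl-3-(4-methylpent-3-en-1-yl)oxiran-2-yl]methanol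
Conditions: Ti(OiPr)4 (5 mol%), D-(−)-diethyl tartrate (7 mol%), t-BuOOH, 4 Å MS, CH2Cl2, −20 °C
Reagents that add atoms: tert-butyl hydroperoxide, CC(C)(C)OO
Why: Sharpless asymmetric epoxidation, hydroxyl-directed to the 2,3-alkene only, with the D-tartrate complex delivering oxygen to the face that gives the (2R,3R)-epoxide.

Step 8
Reactants: 14 (2R,3R)-2,3-epoxygeraniol
Product: 15 (2S,3R)-2-(chloromethyl)-3-methyl-3-(4-methylpent-3-en-1-yl)oxirane
Conditions: PPh3, CCl4, NaHCO3, reflux
Reagents that add atoms: carbon tetrachloride, ClC(Cl)(Cl)Cl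
Why: Appel chlorination of the primary alcohol through its alkoxyphosphonium salt, which leaves the epoxide stereocentres untouched (descriptor change at C2 by priority only).

Step 9
Reactants: 15 (2S,3R)-2-(chloromethyl)-3-methyl-3-(4-methylpent-3-en-1-yl)oxirane
Product: 16 3-[(2R,3S)-3-(chloromethyl)-2-methyloxiran-2-yl]propanal
Conditions: O3, CH2Cl2, −78 °C; then Me2S
Reagents that add atoms: ozone, [O-][O+]=O
Why: Ozonolysis of the only alkene with reductive work-up; doing it before the epoxide is opened avoids lactol formation.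

Step 10
Reactants: 16 3-[(2R,3S)-3-(chloromethyl)-2-methyloxiran-2-yl]propanal
Product: 17 (2S,3R)-2-(chloromethyl)-3-(4,4-dichlorobut-3-en-1-yl)-3-methyloxirane
Conditions: PPh3 (4 equiv), BrCCl3 (2 equiv), CH2Cl2, 0 °C to rt
Reagents that add atoms: bromotrichloromethane, BrC(Cl)(Cl)Cl
Why: Wittig-type dichloromethylenation by Ph3P=CCl2 made in the flask, which reacts with the aldehyde faster than the phosphine reagents touch the epoxide.

Step 11
Reactants: 17 (2S,3R)-2-(chloromethyl)-3-(4,4-dichlorobut-3-en-1-yl)-3-methyloxirane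
Product: 18 (2S,3S)-1,7,7-trichloro-3-methylhept-6-ene-2,3-diol
Conditions: HClO4 (cat.), THF/H2O, 0 °C
Reagents that add atoms: water, O
Why: Acid-catalysed epoxide hydrolysis in which water attacks the tertiary carbon C3 with inversion (C2 is deactivated by its CH2Cl group and keeps its oxygen), giving the anti-diol with the (2S,3S) configuration.

Step 12
Reactants: 18 (2S,3S)-1,7,7-trichloro-3-methylhept-6-ene-2,3-diol
Product: 19 (2S,3S)-2-[(tert-butyldimethylsilyl)oxy]-1,7,7-trichloro-3-methylhept-6-en-3-ol
Conditions: TBSOTf (1.05 equiv), 2,6-lutidine, CH2Cl2, −78 °C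
Reagents that add atoms: tert-butyldimethylsilyl trifluoromethanesulfonate, CC(C)(C)[Si](C)(C)OS(=O)(=O)C(F)(F)F
Why: Selective silylation of the secondary over the tertiary alcohol at low temperature, which prevents base-induced closure of the chlorohydrin to an epoxide in step 13.

Step 13
Reactants: 12 {[(1R,2R,4R)-4-bromo-2-ethenyl-1,3,3-trimethylcyclohexyl]oxy}triethylsilane; 19 (2S,3S)-2-[(tert-butyldimethylsilyl)oxy]-1,7,7-trichloro-3-methylhept-6-en-3-ol
Product: 21 (2S,3S,Z)-9-[(1R,3R,6R)-3-bromo-2,2,6-trimethyl-6-(triethylsilyloxy)cyclohexyl]-2-(tert-butyldimethylsilyloxy)-1,7-dichloro-3-methylnon-6-en-3-ol, via B-alkyl-9-BBN 20 (not isolated)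
Conditions: 12, 9-BBN, THF, rt; then 19, Pd2(dba)3 (2.5 mol%), XantPhos (5 mol%), aq. K3PO4, THF, 60 °C
Reagents that add atoms: none
Why: Anti-Markovnikov hydroboration followed by a B-alkyl Suzuki–Miyaura coupling in which Pd inserts only into the less hindered C–Cl bond trans to the chain of the gem-dichloroalkene, giving the (Z)-chloroalkene with the new CH2 trans to the chain.

Step 14
Reactants: 21 the (Z)-chloroalkene of step 13
Product: 22 (2S,3S,E)-9-[(1R,3R,6R)-3-bromo-2,2,6-trimethyl-6-(triethylsilyloxy)cyclohexyl]-2-(tert-butyldimethylsilyloxy)-1-chloro-3,7-dimethylnon-6-en-3-ol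
Conditions: MeZnCl (3 equiv), Pd(P(t-Bu)3)2 (5 mol%), THF/NMP, 50 °C
Reagents that add atoms: methylzinc chloride, C[Zn]Cl
Why: Negishi coupling of the alkenyl chloride with retention of geometry, which gives the (E)-trisubstituted alkene, while the unactivated alkyl bromide and alkyl chloride do not undergo oxidative addition with this catalyst.

Step 15
Reactants: 22 the (E)-trisubstituted alkene of step 14
Product: 23 the bis-silyl ether of the target (C1–OTES on the cyclohexane, OTBS on the chlorohydrin)
Conditions: bromodiethylsulfonium bromopentachloroantimonate (1.1 equiv), MeNO2, −25 °C, 5 min; aq. Na2SO3/NaHCO3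
Reagents that add atoms: bromodiethylsulfonium bromopentachloroantimonate, CC[S+](Br)CC.Cl[Sb-](Cl)(Cl)(Cl)(Cl)Br
Why: Bromoetherification in which the bromonium ion of the only alkene is opened anti at its tertiary carbon by the free tertiary OH (6-endo, Markovnikov) through a chair with Br equatorial, the bulky CH(OTBS)CH2Cl group equatorial and both methyl groups axial, so the E-geometry puts Br cis to the adjacent ring methyl and the existing carbinol centre selects the alkene face.

Step 16
Reactants: 23 the bis-silyl ether of the target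
Product: 24 (1R,2R,4R)-4-bromo-2-{2-[(2S,3R,6S)-3-bromo-6-[(1S)-2-chloro-1-hydroxyethyl]-2,6-dimethyloxan-2-yl]ethyl}-1,3,3-trimethylcyclohexan-1-ol
Conditions: HF·pyridine, THF, 0 °C to rt
Reagents that add atoms: none
Why: Acidic fluoride desilylation removes both silyl ethers without the base that would close the chlorohydrin to an epoxide.

Compound list
1 | methyl 3,3-dimethylpent-4-enoate | COC(=O)CC(C)(C)C=C | starting material
2 | 3,3-dimethylpent-4-enal | O=CCC(C)(C)C=C | intermediate
3 | (S)-2-bromo-3,3-dimethylpent-4-enal | O=C[C@@H](Br)C(C)(C)C=C | intermediate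
4 | (S)-2-bromo-3,3-dimethylpent-4-en-1-ol | OC[C@@H](Br)C(C)(C)C=C | intermediate
5 | (S)-2-bromo-3,3-dimethylpent-4-en-1-yl trifluoromethanesulfonate | O=S(=O)(OC[C@@H](Br)C(C)(C)C=C)C(F)(F)F | intermediate
6 | N,N-dimethylhydrazone of (R)-5-bromo-6,6-dimethyloct-7-en-2-one | CN(C)N=C(C)CC[C@@H](Br)C(C)(C)C=C | intermediate
7 | (R)-5-bromo-6,6-dimethyloct-7-en-2-one | CC(=O)CC[C@@H](Br)C(C)(C)C=C | intermediate
8 | (R,E)-5-bromo-9-chloro-6,6-dimethylnon-7-en-2-one | CC(=O)CC[C@@H](Br)C(C)(C)/C=C/CCl | intermediate
9 | allylchromium(III) dichloride derived from 8 (THF-solvated, E σ-allyl form) | CC(=O)CC[C@@H](Br)C(C)(C)/C=C/C[Cr](Cl)Cl | intermediate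
10 | {[(1R,2R,4R)-4-bromo-2-ethenyl-1,3,3-trimethylcyclohexyl]oxy}trimethylsilane | CC1(C)[C@H](Br)CC[C@@](C)(O[Si](C)(C)C)[C@@H]1C=C | intermediate
11 | (1R,2R,4R)-4-bromo-2-ethenyl-1,3,3-trimethylcyclohexan-1-ol | CC1(C)[C@H](Br)CC[C@@](C)(O)[C@@H]1C=C | intermediate
12 | {[(1R,2R,4R)-4-bromo-2-ethenyl-1,3,3-trimethylcyclohexyl]oxy}triethylsilane | CC1(C)[C@H](Br)CC[C@@](C)(O[Si](CC)(CC)CC)[C@@H]1C=C | intermediate
13 | geraniol | CC(C)=CCC/C(C)=C/CO | starting material
14 | (2R,3R)-2,3-epoxygeraniol | CC(C)=CCC[C@@]1(C)O[C@@H]1CO | intermediate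
15 | (2S,3R)-2-(chloromethyl)-3-methyl-3-(4-methylpent-3-en-1-yl)oxirane | CC(C)=CCC[C@@]1(C)O[C@@H]1CCl | intermediate
16 | 3-[(2R,3S)-3-(chloromethyl)-2-methyloxiran-2-yl]propanal | O=CCC[C@@]1(C)O[C@@H]1CCl | intermediate
17 | (2S,3R)-2-(chloromethyl)-3-(4,4-dichlorobut-3-en-1-yl)-3-methyloxirane | ClC(Cl)=CCC[C@@]1(C)O[C@@H]1CCl | intermediate
18 | (2S,3S)-1,7,7-trichloro-3-methylhept-6-ene-2,3-diol | ClC(Cl)=CCC[C@](C)(O)[C@H](O)CCl | intermediate
19 | (2S,3S)-2-[(tert-butyldimethylsilyl)oxy]-1,7,7-trichloro-3-methylhept-6-en-3-ol | ClC(Cl)=CCC[C@](C)(O)[C@H](O[Si](C)(C)C(C)(C)C)CCl | intermediate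
20 | 9-{2-[(1R,3R,6R)-3-bromo-2,2,6-trimethyl-6-(triethylsilyloxy)cyclohexyl]ethyl}-9-borabicyclo[3.3.1]nonane | CC1(C)[C@H](Br)CC[C@@](C)(O[Si](CC)(CC)CC)[C@@H]1CCB1C2CCCC1CCC2 | intermediate
21 | (2S,3S,Z)-9-[(1R,3R,6R)-3-bromo-2,2,6-trimethyl-6-(triethylsilyloxy)cyclohexyl]-2-(tert-butyldimethylsilyloxy)-1,7-dichloro-3-methylnon-6-en-3-ol | CC1(C)[C@H](Br)CC[C@@](C)(O[Si](CC)(CC)CC)[C@@H]1CC/C(Cl)=C/CC[C@](C)(O)[C@H](O[Si](C)(C)C(C)(C)C)CCl | intermediate
22 | (2S,3S,E)-9-[(1R,3R,6R)-3-bromo-2,2,6-trimethyl-6-(triethylsilyloxy)cyclohexyl]-2-(tert-butyldimethylsilyloxy)-1-chloro-3,7-dimethylnon-6-en-3-ol | CC1(C)[C@H](Br)CC[C@@](C)(O[Si](CC)(CC)CC)[C@@H]1CC/C(C)=C/CC[C@](C)(O)[C@H](O[Si](C)(C)C(C)(C)C)CCl | intermediate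
23 | bis-silyl ether of the target (cyclohexane C1–OTES, side-chain OTBS; all seven stereocentres as in the target) | CC1(C)[C@H](Br)CC[C@@](C)(O[Si](CC)(CC)CC)[C@@H]1CC[C@]1(C)O[C@](C)([C@H](O[Si](C)(C)C(C)(C)C)CCl)CC[C@H]1Br | intermediate
24 | (1R,2R,4R)-4-bromo-2-{2-[(2S,3R,6S)-3-bromo-6-[(1S)-2-chloro-1-hydroxyethyl]-2,6-dimethyloxan-2-yl]ethyl}-1,3,3-trimethylcyclohexan-1-ol | CC1(C)[C@H](Br)CC[C@@](C)(O)[C@@H]1CC[C@]1(C)O[C@](C)([C@H](O)CCl)CC[C@H]1Br | target

Total step count: 16. Longest linear sequence: 10 steps (steps 1–6 and 13–16; the geraniol branch, steps 7–12 and 13–16, is equally long).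

Steps most likely to fail

Step 5. The face discrimination with respect to the C–Br centre rests mainly on the ligand, and the hindered γ-carbon may add so slowly that protonation or dimerization of the allylchromium competes. The fallback sets out from 7 and returns at 11. An aldehyde-selective, nitrite-modified Wacker oxidation of the neopentyl vinyl group of 7 (PdCl2(MeCN)2, CuCl2, AgNO2, t-BuOH/MeNO2, O2) should give the keto aldehyde (R)-4-bromo-3,3-dimethyl-7-oxooctanal F1. A proline-catalysed 6-enolexo aldol cyclization (matched proline antipode, DMF, rt) would close the same ring bond under amine-catalyst control and give the hydroxy aldehyde (1R,2R,5R)-5-bromo-2-hydroxy-2,6,6-trimethylcyclohexane-1-carbaldehyde F2. A non-basic methylenation (Zn, CH2Br2, TiCl4, THF) would then return to 11.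

Step 15. Closure may go 5-exo to the tetrahydrofuran, or the bromonium ion may form on the wrong alkene face. The fallback sets out from 22 and returns at 23. Intramolecular oxymercuration (Hg(OCOCF3)2, MeNO2, 0 °C; then aq. KBr) is reversible and should settle on the all-chair tetrahydropyran, giving the organomercurial 3-bromomercurio analogue of 23 F3. Bromodemercuration with retention (Br2, LiBr, pyridine, 0 °C) would then give 23.

Step 3. The basic azaenolate may eliminate the β-bromo triflate, by E2 or by attack at bromine, instead of substituting it. The fallback sets out from 2 and returns at 7. The α-bromination of step 2 is run as before, and the crude bromo aldehyde 3 is trapped in the same flask with 1-(triphenylphosphoranylidene)propan-2-one to give the dienone (R,E)-5-bromo-6,6-dimethylocta-3,7-dien-2-one F4. Conjugate reduction of the enone with [(Ph3P)CuH]6 (wet benzene, rt) would give 7.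

Further compounds
F1 | step 5 | (R)-4-bromo-3,3-dimethyl-7-oxooctanal | CC(=O)CC[C@@H](Br)C(C)(C)CC=O
F2 | step 5 | (1R,2R,5R)-5-bromo-2-hydroxy-2,6,6-trimethylcyclohexane-1-carbaldehyde | CC1(C)[C@H](Br)CC[C@@](C)(O)[C@@H]1C=O
F3 | step 15 | 3-bromomercurio analogue of 23 (HgBr in place of the oxane bromine, same configuration) | CC1(C)[C@H](Br)CC[C@@](C)(O[Si](CC)(CC)CC)[C@@H]1CC[C@]1(C)O[C@](C)([C@H](O[Si](C)(C)C(C)(C)C)CCl)CC[C@H]1[Hg]Br
F4 | step 3 | (R,E)-5-bromo-6,6-dimethylocta-3,7-dien-2-one | CC(=O)/C=C/[C@@H](Br)C(C)(C)C=C
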